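## Analysis of the target

- **Skeleton.** The target is a biflavone of the 8,6''-linked type. Unit 1 is acacetin (5,7-dihydroxy-4'-methoxyflavone) bonded through C8. Unit 2 (double-primed atoms) is apigenin 7-methyl ether bonded through C6''.
- **Rings.** Each unit is a 2-aryl-4H-chromen-4-one built from a phloroglucinol-type ring A, a pyranone ring C and a para-oxygenated ring B. The molecule therefore has six rings, ten oxygens and no sp3 carbon apart from the two methyl groups.
- **Stereochemistry.** There is no stereocentre. The only stereogenic element is the C8–C6'' axis, which carries four ortho oxygen functions (C7–OH and O1 on one side, C5''–OH and C7''–OMe on the other) and is written without a descriptor.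
- **Sensitive groups.** There are four free phenols, two of them chelated to C4=O and C4''=O. The two methyl ethers must sit on O4' and O7'' and nowhere else. The pyranone rings open in hot strong alkali and can reclose the other way round in hot strong acid, which interconverts 6- and 8-linked isomers.
- **Difficulty.** The central bond joins two fully ortho-substituted, electron-rich carbons. Six phenolic oxygens of similar reactivity must be told apart. Unit 2 must be attached at C6'' and not at C8'', two positions that differ only in which ortho oxygen belongs to ring C.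
- **Feature used.** The strategy rests on ring A of unit 2. Its carbons C5'' (oxygen), C6'' (aryl), C7'' (methoxy), C8'' (hydrogen) and C8a'' (oxygen) are C2, C3, C4, C5 and C6 of a 3-aryl-4-methoxy-2-pyrone.
- **The sixth atom.** C4a'' is the methylene carbon of a 2-oxoalkyl side chain on pyrone C6. Ring A can therefore be made by opening the lactone and closing C4a''–C5''. A cinnamoyl-derived polyketide chain faces the same choice between lactone and arene in flavonoid biosynthesis.

## Retrosynthetic reasoning

**19 to 18.** The three O–benzyl bonds at O5, O7 and O4''' are cut last.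
- These phenols would consume base and poison the metal-mediated steps, so they are masked throughout.
- Benzyl is chosen because its removal is neutral and reductive. It leaves the two methyl ethers and both pyranone rings alone.
- The C5'' hydroxyl needs no mask. It appears late and is tied up in a hydrogen bond to C4''=O.

**18 to 16 (through 17).** The O1''–C2'' bond is cut and two hydrogens are put back, which turns ring C of unit 2 into the chalcone 16.
- The cut is made here because a chalcone is what the ring A construction delivers.
- C2'', C3'', C4'' and the whole ring B then arrive as one cinnamoyl unit.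
- The forward oxidative cyclisation has to use the C8a'' hydroxyl and not the C5'' hydroxyl.

**16 to 14 (through 15).** The C4a''–C5'' bond is cut, which unfolds ring A of unit 2 into the pyrone 14.
- This removes a tetra-oxygenated, fully substituted arene from the problem and replaces it by a flat heterocycle that is far easier to functionalise.
- The methoxy group on pyrone C4 is already the C7'' methoxy group, so no selective methylation of a polyphenol is needed.
- The forward reaction must open the lactone, keep the chain folded, and close carbon onto the ester (Claisen mode) rather than any other way.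

**14 to 8 and 11 (through 12 and 13).** The C4a''–C4'' bond between the side-chain methylene and the cinnamoyl carbonyl is cut.
- The nucleophile is the carbanion 12 of the 6-methyl group of 8. The electrophile is the amide 11.
- The acylation is placed after the aryl–pyrone coupling and not before it. A bromopyrone that already carried the acidic methylene and the enone would be deprotonated by the coupling base and would offer an alkene to the palladium intermediate. Lithiation of a bromopyrone also invites halogen transfer.
- The amide 11 is preferred to the ester 10 as acyl donor. Its adduct 13 survives until the quench, so the more acidic product cannot destroy the carbanion.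

**8 to 4 and 7.** The C8–C6'' bond is cut as an aryl–pyrone bond.
- It is the only bond between the two halves.
- Making it at the pyrone stage means one partner has only a carbonyl oxygen and a methoxy group beside the reacting carbon, instead of a complete flavone.
- The forward cross-coupling must outrun loss of boron from the hindered, electron-rich 4.

**4 to 3 to 2 to 1.** The C8–B and C8–I bonds are cut in turn, then the two benzyl ethers, which leads to acacetin 1.
- Unit 1 is bought complete, with its 4'-methoxy group in place.
- Alkylating both phenols first is what steers the iodination to C8.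

**7 to 6 to 5, and 11 to 10 to 9.** The bromide and the O-methyl group are removed from 7 to reach the lactone 5. The amide and benzyl groups are removed from 11 to reach the acid 9. Both branches are short functional-group sequences on cheap materials.

## Alternatives that were turned down

**Alternative 1: fluorine placeholders, O1–C8a closed by SNAr.**
- **Disconnection.** The O1–C8a bond of ring C of unit 1 is cut, with fluorine standing in for oxygen at C8a and C7.
- **Key step.** The 1-(6-benzyloxy-2,4-difluoro-3-arylphenyl)-3-(4-methoxyphenyl)propane-1,3-dione A1, whose 3-aryl group is the protected unit 2, is enolised by a mild carbonate base in a dipolar aprotic solvent. The enolate oxygen displaces the ortho fluorine to give the 7-fluoro biflavone A2.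
- **For.** Only one leaving group lies within reach of the enolate oxygen, so the ring can close in one sense only. On this point the plan is stronger than step 11 of the chosen route. Enolate SNAr on an ortho-fluoroaryl ketone is also dependable.
- **Against, endgame.** A2 does not yet have the oxygen pattern of the target. The C7 fluorine must be exchanged in a second SNAr at a carbon buried next to unit 2, activated only through a carbonyl that has by then become a vinylogous ester.
- **Against, fragments.** The central bond would have to join a 6-haloflavone flanked by two alkoxy groups to a 2,6-difluoroaryl metal species, a class that loses its metal very easily. Unit 2 needs its own full synthesis with selective 7''-O-methylation, and the fluoroarene is a purpose-made building block.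
- **Comparison.** The chosen route gives up the unambiguous closure. In its place it has every oxygen in position from the start, two of three starting materials that already hold complete substructures, a less crowded coupling and fewer steps.

**Alternative 2: three-plus-three annulation, C8–C7 and C4a–C5.**
- **Disconnection.** Both bonds are cut, so that ring A of unit 1 is assembled from three pyranone-side carbons and three malonate carbons.
- **Key step.** The 2-(arylmethyl)-6-(4-methoxyphenyl)-4-pyranone A3 is lithiated at its benzylic carbon and acylated by bis(2,4,6-trichlorophenyl) malonate A4. Heating should close the second bond and give the 5,7-diol A5.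
- **For.** No biaryl cross-coupling is needed, because the arene grows around a carbon that already bears unit 2. Two bonds and a free 5,7-diol result from one operation. In convergence and in avoiding the hindered coupling it is stronger than the chosen route.
- **Against, first acylation.** The first acylation takes place at a hindered, doubly stabilised carbanion, and its product is at once deprotonated.
- **Against, second bond.** The second bond needs the weakly nucleophilic C3 of a 4-pyranone to trap an acylketene at high temperature. Activated malonates normally react with carbon–oxygen dinucleophiles to give hydroxypyrones, so carbon–carbon closure here has no close model. Strong base also meets the electrophilic flavone of unit 2, and A3 is itself a multistep target.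
- **Comparison.** The chosen route forms only one bond in its key step. That step belongs to a reaction type shown on the same substrate class, runs at the boiling point of methanol, and has its competing mode blocked by the substrate.

**Alternative 3: thermal annulation of an arylphloroglucinol, C4''–C4a'' and O1''–C2''.**
- **Disconnection.** Both bonds are cut, which removes ring C of unit 2 and leaves a symmetric arylphloroglucinol.
- **Key step.** The 8-(2,4,6-trihydroxyphenyl)flavone A6 is heated without acid with ethyl 4-benzyloxybenzoylacetate A7 (Mentzer pyrone synthesis) to give the 7''-hydroxy biflavone A8.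
- **For.** The two free ring positions of A6 are equivalent, the β-keto ester brings ring B and three carbons at once, and the sequence is shorter than the chosen one. On step count it is stronger.
- **Against, regiochemistry.** After C-acylation the ring can still close through the hydroxyl para to the flavonyl group or through the one ortho to it. The 6''/8'' question is therefore the same as in step 11 and is settled at about 250 °C, where no kinetic preference can be expected.
- **Against, conditions and extra work.** Melt conditions threaten the benzyl ethers and favour the coumarin mode. A8 still needs selective methylation of the hindered 7''-hydroxyl. A6 requires a tetra-ortho-substituted coupling with a trioxygenated arene followed by deprotection.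
- **Comparison.** The chosen route costs more steps. It has the C7'' methoxy group built in, a mild key step, and a ring closure at 120 °C in which steric and hydrogen-bond differences still count.

Key step: step 10

Assumption: the target SMILES holds no descriptor for the hindered C8–C6'' axis, so the biaryl is made as the racemate and no step controls the axis.

In the names below, "flavon-8-yl" means the 5,7-bis(benzyloxy)-2-(4-methoxyphenyl)-4-oxo-4H-chromen-8-yl group.

## Route

Step 1
Reactants: 1 acacetin (5,7-dihydroxy-4'-methoxyflavone)
Product: 2 5,7-di-O-benzylacacetin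
Conditions: BnBr, K2CO3, DMF, 80 °C
Reagents that add atoms: benzyl bromide, BrCc1ccccc1
Why: Williamson ether synthesis; the acidic 7-OH reacts first and the chelated 5-OH follows with excess benzyl bromide in hot DMF. Both phenols must be masked so that the iodination goes to C8 and the later bases meet no acidic proton.

Step 2
Reactants: 2 5,7-di-O-benzylacacetin
Product: 3 8-iodo-5,7-di-O-benzylacacetin
Conditions: NIS, TFA (cat.), CH2Cl2, 0 °C to rt, dark
Reagents that add atoms: N-iodosuccinimide, O=C1CCC(=O)N1I
Why: Electrophilic aromatic iodination of ring A, by far the most electron-rich arene of 2. With the 5-oxygen alkylated, 5,7-dialkoxyflavones are halogenated at C8, which lies next to the tied-back ring oxygen, and not at C6, which lies between two benzyloxy groups.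

Step 3
Reactants: 3 8-iodo-5,7-di-O-benzylacacetin
Product: 4 5,7-di-O-benzylacacetin-8-boronic acid pinacol ester
Conditions: pinacolborane, Et3N, PdCl2(MeCN)2, SPhos, 1,4-dioxane, 80 °C
Reagents that add atoms: pinacolborane, [H]B1OC(C)(C)C(C)(C)O1
Why: Palladium-catalysed borylation of an aryl iodide with pinacolborane (Masuda variant of the Miyaura borylation), which with a bulky electron-rich biarylphosphine suits di-ortho-substituted, electron-rich halides. The flavone carbonyl is a vinylogous ester and is inert, as are the benzyl ethers.

Step 4
Reactants: 5 4-hydroxy-6-methyl-2H-pyran-2-one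
Product: 6 4-methoxy-6-methyl-2H-pyran-2-one
Conditions: Me2SO4, K2CO3, acetone, reflux
Reagents that add atoms: dimethyl sulfate, COS(=O)(=O)OC
Why: O-Alkylation of a vinylogous acid; with a carbonate base in acetone the 4-oxygen is methylated and the 2-pyrone form is kept. This methyl group ends as the C7'' methoxy group of 19.

Step 5
Reactants: 6 4-methoxy-6-methyl-2H-pyran-2-one
Product: 7 3-bromo-4-methoxy-6-methyl-2H-pyran-2-one
Conditions: NBS, CH2Cl2, rt, dark
Reagents that add atoms: N-bromosuccinimide, O=C1CCC(=O)N1Br
Why: Electrophilic bromination of an enol ether; C3 is β to the methoxy oxygen and α to the lactone carbonyl and is the most nucleophilic ring carbon. Ionic conditions in the dark leave the 6-methyl group untouched.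

Step 6
Reactants: 4 5,7-di-O-benzylacacetin-8-boronic acid pinacol ester; 7 3-bromo-4-methoxy-6-methyl-2H-pyran-2-one
Product: 8 3-(flavon-8-yl)-4-methoxy-6-methyl-2H-pyran-2-one
Conditions: Pd(OAc)2, SPhos, K3PO4, toluene/H2O, 90 °C
Reagents that add atoms: none
Why: Suzuki–Miyaura coupling; the C–Br bond α to the lactone carbonyl adds readily to zerovalent palladium, and SPhos speeds up transmetalation and reductive elimination at hindered centres. One partner is a flat pyrone whose ortho groups are only a carbonyl oxygen and a methoxy group, so the crowding is lower than between two flavones. Coupling the simple methylpyrone keeps an acidic methylene and an enone out of the basic palladium step.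

Step 7
Reactants: 9 (E)-4-hydroxycinnamic acid
Product: 10 benzyl (E)-4-benzyloxycinnamate
Conditions: BnBr, K2CO3, DMF, 60 °C
Reagents that add atoms: benzyl bromide, BrCc1ccccc1
Why: Williamson-type alkylation of phenoxide and carboxylate in one operation; the E alkene is not touched.

Step 8
Reactants: 10 benzyl (E)-4-benzyloxycinnamate
Product: 11 (E)-3-(4-benzyloxyphenyl)-N-methoxy-N-methylacrylamide
Conditions: MeNH(OMe)·HCl, iPrMgCl, THF, −20 to 0 °C
Reagents that add atoms: N,O-dimethylhydroxylamine hydrochloride, CNOC.Cl
Why: Aminolysis of an ester by the chloromagnesium amide formed in the flask (Weinreb amide synthesis from an ester). The β-aryl group with its para oxygen donor makes conjugate addition of the amide unfavourable.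

Step 9
Reactants: 8 3-(flavon-8-yl)-4-methoxy-6-methyl-2H-pyran-2-one; 11 (E)-3-(4-benzyloxyphenyl)-N-methoxy-N-methylacrylamide
Product: 14 3-(flavon-8-yl)-4-methoxy-6-[(E)-4-(4-benzyloxyphenyl)-2-oxobut-3-enyl]-2H-pyran-2-one, via lithium dienolate 12 (not isolated), via tetrahedral lithium adduct 13 (not isolated)
Conditions: LiN(SiMe3)2, THF, −78 °C; then 11, −78 to −20 °C; aq. NH4Cl
Reagents that add atoms: none
Why: Weinreb ketone synthesis with a vinylogous ester enolate; LiN(SiMe3)2 deprotonates the 6-methyl group, the only acidic C–H of 8 now that C3 is blocked, and 12 adds to the amide carbonyl of 11. The chelated adduct 13 holds until the quench, so the more acidic ketone 14 cannot protonate unreacted 12 and no second addition occurs. The flavone offers only vinylic and aromatic protons and a weakly electrophilic carbonyl, which are left alone at low temperature.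

Step 10
Reactants: 14 3-(flavon-8-yl)-4-methoxy-6-[(E)-4-(4-benzyloxyphenyl)-2-oxobut-3-enyl]-2H-pyran-2-one
Product: 16 (E)-4-benzyloxy-3'-(flavon-8-yl)-2',6'-dihydroxy-4'-methoxychalcone, via ring-opened methyl ester 15 (not isolated)
Conditions: Mg(OMe)2 (commercial solution in MeOH), MeOH/THF, reflux; then cold 1 M HCl
Reagents that add atoms: magnesium dimethoxide, C[O-].C[O-].[Mg+2] (one methoxide enters 15 and leaves again as methanol, so that 16 is an isomer of 14)
Why: This is the Mg(OMe)2-mediated recyclisation of a 6-(2-oxoalkyl)-4-oxy-2-pyrone to an acylphloroglucinol, the Claisen mode of the biomimetic triketo ester cyclisations. Methoxide adds to the lactone carbonyl C2 of 14 (the later C5'') and expels the C6 enolate to give 15, while its attack at C4 only exchanges methoxy for methoxy and changes nothing. In 15 the C6''=C7'' enol ether still has the ester and the C8'' methylene on the same side, so the chain is folded for closure. The most acidic site is the methylene between the two ketones (C4a''); magnesium holds it as a planar diketonate chelate, this carbon attacks the ester carbonyl in a 6-exo-trig closure, and loss of methanol followed by enolisation to the arene makes the step irreversible. The selectivity needed is Claisen over aldol closure: the aldol nucleophile would be C6'', which bears the flavon-8-yl group and is locked in the enol ether, so an aldol adduct could not aromatise and would revert, and from C4a'' no other electrophile lies at six-ring distance. As part of the diketonate the cinnamoyl unit is a poor Michael acceptor, which shields it from methoxide and from the C8'' methylene. No stereocentre is formed and the E alkene is untouched. Cold acidic work-up releases 16 from its magnesium chelate before it can close to a flavanone.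

Step 11
Reactants: 16 (E)-4-benzyloxy-3'-(flavon-8-yl)-2',6'-dihydroxy-4'-methoxychalcone
Product: 18 5,7,4'''-tri-O-benzyl ether of the target, via racemic flavanone 17 (not isolated)
Conditions: I2 (cat.), DMSO, 120 °C
Reagents that add atoms: none
Why: Iodine/DMSO oxidative cyclisation of a 2'-hydroxychalcone; intramolecular oxa-Michael addition gives 17 as a racemate, α-iodination and loss of HI give the flavone and erase the stereocentre, and DMSO reoxidises HI. Of the two ortho hydroxyls, the C5'' one is wedged between the perpendicular flavon-8-yl group and the carbonyl and stays locked in the hydrogen bond to C4''=O, so the free, unhindered C8a'' hydroxyl should be the nucleophile. Catalytic iodine and the absence of strong acid guard against ring iodination and Wessely–Moser-type isomerisation.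

Step 12
Reactants: 18 5,7,4'''-tri-O-benzyl ether of the target
Product: 19 target biflavone (CNP0253922.0)
Conditions: H2 (1 atm), Pd/C, THF/MeOH, rt
Reagents that add atoms: none
Why: Hydrogenolysis of three aryl benzyl ethers over palladium on carbon. The methyl ethers, the chelated phenol and the conjugated C2=C3 bonds of both flavones are normally not reduced at room temperature and one atmosphere.

## Compound list

1 | acacetin (5,7-dihydroxy-4'-methoxyflavone) | COc1ccc(-c2cc(=O)c3c(O)cc(O)cc3o2)cc1 | starting material
2 | 5,7-di-O-benzylacacetin | COc1ccc(-c2cc(=O)c3c(OCc4ccccc4)cc(OCc4ccccc4)cc3o2)cc1 | intermediate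
3 | 8-iodo-5,7-di-O-benzylacacetin | COc1ccc(-c2cc(=O)c3c(OCc4ccccc4)cc(OCc4ccccc4)c(I)c3o2)cc1 | intermediate
4 | 5,7-di-O-benzylacacetin-8-boronic acid pinacol ester | COc1ccc(-c2cc(=O)c3c(OCc4ccccc4)cc(OCc4ccccc4)c(B4OC(C)(C)C(C)(C)O4)c3o2)cc1 | intermediate
5 | 4-hydroxy-6-methyl-2H-pyran-2-one | Cc1cc(O)cc(=O)o1 | starting material
6 | 4-methoxy-6-methyl-2H-pyran-2-one | COc1cc(C)oc(=O)c1 | intermediate
7 | 3-bromo-4-methoxy-6-methyl-2H-pyran-2-one | COc1cc(C)oc(=O)c1Br | intermediate
8 | 3-(flavon-8-yl)-4-methoxy-6-methyl-2H-pyran-2-one | COc1cc(C)oc(=O)c1-c1c(OCc2ccccc2)cc(OCc2ccccc2)c2c(=O)cc(-c3ccc(OC)cc3)oc12 | intermediate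
9 | (E)-4-hydroxycinnamic acid | O=C(O)/C=C/c1ccc(O)cc1 | starting material
10 | benzyl (E)-4-benzyloxycinnamate | O=C(OCc1ccccc1)/C=C/c1ccc(OCc2ccccc2)cc1 | intermediate
11 | (E)-3-(4-benzyloxyphenyl)-N-methoxy-N-methylacrylamide | CON(C)C(=O)/C=C/c1ccc(OCc2ccccc2)cc1 | intermediate
12 | lithium dienolate of 8 (lithium 3-(flavon-8-yl)-4-methoxy-6-methylidene-6H-pyran-2-olate), not isolated | C=C1C=C(OC)C(c2c(OCc3ccccc3)cc(OCc3ccccc3)c3c(=O)cc(-c4ccc(OC)cc4)oc23)=C(O[Li])O1 | intermediate
13 | racemic tetrahedral lithium adduct of 12 and 11, not isolated | O=c1oc(CC(O[Li])(N(C)OC)/C=C/c2ccc(OCc3ccccc3)cc2)cc(OC)c1-c1c(OCc2ccccc2)cc(OCc2ccccc2)c2c(=O)cc(-c3ccc(OC)cc3)oc12 | intermediate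
14 | 3-(flavon-8-yl)-4-methoxy-6-[(E)-4-(4-benzyloxyphenyl)-2-oxobut-3-enyl]-2H-pyran-2-one | O=c1oc(CC(=O)/C=C/c2ccc(OCc3ccccc3)cc2)cc(OC)c1-c1c(OCc2ccccc2)cc(OCc2ccccc2)c2c(=O)cc(-c3ccc(OC)cc3)oc12 | intermediate
15 | methyl (2E,8E)-9-(4-benzyloxyphenyl)-2-(flavon-8-yl)-3-methoxy-5,7-dioxonona-2,8-dienoate (drawn in the neutral keto form), not isolated | COC(=O)/C(c1c(OCc2ccccc2)cc(OCc2ccccc2)c2c(=O)cc(-c3ccc(OC)cc3)oc12)=C(OC)\CC(=O)CC(=O)/C=C/c1ccc(OCc2ccccc2)cc1 | intermediate
16 | (E)-4-benzyloxy-3'-(flavon-8-yl)-2',6'-dihydroxy-4'-methoxychalcone | O=C(/C=C/c1ccc(OCc2ccccc2)cc1)c1c(O)cc(OC)c(-c2c(OCc3ccccc3)cc(OCc3ccccc3)c3c(=O)cc(-c4ccc(OC)cc4)oc23)c1O | intermediate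
17 | racemic 2-(4-benzyloxyphenyl)-6-(flavon-8-yl)-5-hydroxy-7-methoxychroman-4-one, not isolated | O=C1CC(c2ccc(OCc3ccccc3)cc2)Oc2cc(OC)c(-c3c(OCc4ccccc4)cc(OCc4ccccc4)c4c(=O)cc(-c5ccc(OC)cc5)oc34)c(O)c21 | intermediate
18 | 5,7,4'''-tri-O-benzyl ether of the target | COc1ccc(-c2cc(=O)c3c(OCc4ccccc4)cc(OCc4ccccc4)c(-c4c(OC)cc5oc(-c6ccc(OCc7ccccc7)cc6)cc(=O)c5c4O)c3o2)cc1 | intermediate
19 | 5,7,5'',4'''-tetrahydroxy-4',7''-dimethoxy-8,6''-biflavone (CNP0253922.0) | COc1ccc(-c2cc(=O)c3c(O)cc(O)c(-c4c(OC)cc5oc(-c6ccc(O)cc6)cc(=O)c5c4O)c3o2)cc1 | target

## Step count and least certain steps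

Total step count: 12.
Longest linear sequence: 8 steps (1, 2, 3, 6, 9, 10, 11, 12).

**Step 10 (key step).**
- **Slow opening.** The base first deprotonates the side-chain methylene. The delocalised anion lowers the electrophilicity of the lactone carbonyl, which is also shielded by the perpendicular flavon-8-yl group.
- **Hindered closure.** The Claisen closure has to take place at an ester carbon next to the same bulky group.
- **Diversion on long heating.** The open chain can relactonise. It can close through a ketone enol oxygen onto C7'' with loss of methanol to give a 4-pyranone. It can also lose the cinnamoyl group by retro-Claisen attack of methoxide.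
- **Fallback.** Ring A of unit 2 is bought instead of built. The path sets out from 4 and comes back at 16.
  - 2',6'-Dihydroxy-4'-methoxyacetophenone F1 is mono-iodinated with NIS (its two free ring positions are equivalent) to give 2',6'-dihydroxy-3'-iodo-4'-methoxyacetophenone F2.
  - Both phenols are masked with MOMCl and NaH to give the bis(methoxymethyl) ether F3.
  - Claisen–Schmidt condensation with 4-benzyloxybenzaldehyde F4 (KOH, EtOH) gives the iodochalcone F5.
  - Suzuki–Miyaura coupling of F5 with 4 (Pd(OAc)2, SPhos, K3PO4) gives the bis(methoxymethyl) ether F6 of the chalcone.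
  - HCl in MeOH/THF removes both acetals and gives 16.
  - The price is a tetra-ortho-substituted aryl–aryl coupling, the crowding the pyrone route avoids.

**Step 11.**
- **Risk.** Regioselectivity between the two ortho hydroxyls may be poor. They differ only in steric environment and hydrogen bonding, the oxa-Michael addition is reversible at 120 °C, and closure through the C5'' hydroxyl would lead into the 8''-linked series. Iodination of the electron-rich C8'' or C6 positions is a minor second risk.
- **Fallback.** The hindered oxygen is masked by a protecting-group relay. The path sets out from 16 and comes back at 19.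
  - One equivalent of MOMCl with iPr2NEt at 0 °C etherifies the exposed C8a'' hydroxyl and gives the mono(methoxymethyl) ether F7.
  - BnBr and Cs2CO3 in DMF benzylate the remaining C5'' hydroxyl to give the fully protected chalcone F8. Any reversible closure of the phenoxide is drained by the irreversible alkylation.
  - HCl in MeOH cleaves the acetal to give the chalcone F9, in which only the C8a'' hydroxyl is free.
  - I2 in DMSO can then give only the 6''-linked tetra-O-benzyl biflavone F10.
  - Hydrogenolysis under the conditions of step 12 gives 19.

**Step 6.**
- **Risk.** Loss of boron from the di-ortho-oxygenated, electron-rich boronate may outrun the slow transmetalation, and reductive elimination at a centre with four ortho substituents may be sluggish.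
- **Fallback.** The polarity of the coupling is reversed. The path sets out from 3 and 7 and comes back at 8.
  - Zinc dust and LiCl in THF insert into the C–Br bond of 7 to give (4-methoxy-6-methyl-2-oxo-2H-pyran-3-yl)zinc bromide F11.
  - F11 is coupled with the iodide 3 in a Negishi reaction (Pd(OAc)2, SPhos, THF, 50 °C).
  - The organozinc is too weakly basic to deprotonate the 6-methyl group, no boronate is involved, and step 3 becomes unnecessary.

**Step 9.**
- **Risk.** The stabilised carbanion may react sluggishly with the amide carbonyl. Conjugate addition to the cinnamoyl β-carbon may compete. Early collapse of the adduct would allow proton transfer from the product to the carbanion.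
- **Fallback.** An aldol addition followed by oxidation replaces the acylation. The path sets out from 8 and 11 and comes back at 14.
  - iBu2AlH in THF at −78 °C reduces 11 to (E)-4-benzyloxycinnamaldehyde F12.
  - The carbanion of 8 (LiN(SiMe3)2, −78 °C) adds 1,2 to this far more reactive carbonyl and gives the racemic allylic alcohol F13.
  - Dess–Martin oxidation gives 14.

## Further compounds

F1 | step 10 | 2',6'-dihydroxy-4'-methoxyacetophenone (purchased) | CC(=O)c1c(O)cc(OC)cc1O
F2 | step 10 | 2',6'-dihydroxy-3'-iodo-4'-methoxyacetophenone | CC(=O)c1c(O)cc(OC)c(I)c1O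
F3 | step 10 | 3'-iodo-4'-methoxy-2',6'-bis(methoxymethoxy)acetophenone | CC(=O)c1c(OCOC)cc(OC)c(I)c1OCOC
F4 | step 10 | 4-benzyloxybenzaldehyde (purchased) | O=Cc1ccc(OCc2ccccc2)cc1
F5 | step 10 | (E)-4-benzyloxy-3'-iodo-4'-methoxy-2',6'-bis(methoxymethoxy)chalcone | O=C(/C=C/c1ccc(OCc2ccccc2)cc1)c1c(OCOC)cc(OC)c(I)c1OCOC
F6 | step 10 | (E)-4-benzyloxy-3'-(flavon-8-yl)-4'-methoxy-2',6'-bis(methoxymethoxy)chalcone | O=C(/C=C/c1ccc(OCc2ccccc2)cc1)c1c(OCOC)cc(OC)c(-c2c(OCc3ccccc3)cc(OCc3ccccc3)c3c(=O)cc(-c4ccc(OC)cc4)oc23)c1OCOC
F7 | step 11 | (E)-4-benzyloxy-3'-(flavon-8-yl)-2'-hydroxy-4'-methoxy-6'-(methoxymethoxy)chalcone | O=C(/C=C/c1ccc(OCc2ccccc2)cc1)c1c(OCOC)cc(OC)c(-c2c(OCc3ccccc3)cc(OCc3ccccc3)c3c(=O)cc(-c4ccc(OC)cc4)oc23)c1O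
F8 | step 11 | (E)-4,2'-bis(benzyloxy)-3'-(flavon-8-yl)-4'-methoxy-6'-(methoxymethoxy)chalcone | O=C(/C=C/c1ccc(OCc2ccccc2)cc1)c1c(OCOC)cc(OC)c(-c2c(OCc3ccccc3)cc(OCc3ccccc3)c3c(=O)cc(-c4ccc(OC)cc4)oc23)c1OCc1ccccc1
F9 | step 11 | (E)-4,2'-bis(benzyloxy)-3'-(flavon-8-yl)-6'-hydroxy-4'-methoxychalcone | O=C(/C=C/c1ccc(OCc2ccccc2)cc1)c1c(O)cc(OC)c(-c2c(OCc3ccccc3)cc(OCc3ccccc3)c3c(=O)cc(-c4ccc(OC)cc4)oc23)c1OCc1ccccc1
F10 | step 11 | 5,7,5'',4'''-tetra-O-benzyl ether of the target | COc1ccc(-c2cc(=O)c3c(OCc4ccccc4)cc(OCc4ccccc4)c(-c4c(OC)cc5oc(-c6ccc(OCc7ccccc7)cc6)cc(=O)c5c4OCc4ccccc4)c3o2)cc1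
F11 | step 6 | (4-methoxy-6-methyl-2-oxo-2H-pyran-3-yl)zinc bromide | COc1cc(C)oc(=O)c1[Zn]Br
F12 | step 9 | (E)-4-benzyloxycinnamaldehyde | O=C/C=C/c1ccc(OCc2ccccc2)cc1
F13 | step 9 | racemic 3-(flavon-8-yl)-6-[(E)-4-(4-benzyloxyphenyl)-2-hydroxybut-3-enyl]-4-methoxy-2H-pyran-2-one | O=c1oc(CC(O)/C=C/c2ccc(OCc3ccccc3)cc2)cc(OC)c1-c1c(OCc2ccccc2)cc(OCc2ccccc2)c2c(=O)cc(-c3ccc(OC)cc3)oc12
A1 | alternative 1 | 1-(6-benzyloxy-2,4-difluoro-3-arylphenyl)-3-(4-methoxyphenyl)propane-1,3-dione, aryl = 5-benzyloxy-2-(4-benzyloxyphenyl)-7-methoxy-4-oxo-4H-chromen-6-yl | COc1ccc(C(=O)CC(=O)c2c(OCc3ccccc3)cc(F)c(-c3c(OC)cc4oc(-c5ccc(OCc6ccccc6)cc5)cc(=O)c4c3OCc3ccccc3)c2F)cc1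
A2 | alternative 1 | 7-deoxy-7-fluoro-5,5'',4'''-tri-O-benzyl analogue of the target | COc1ccc(-c2cc(=O)c3c(OCc4ccccc4)cc(F)c(-c4c(OC)cc5oc(-c6ccc(OCc7ccccc7)cc6)cc(=O)c5c4OCc4ccccc4)c3o2)cc1
A3 | alternative 2 | 2-{[5-benzyloxy-2-(4-benzyloxyphenyl)-7-methoxy-4-oxo-4H-chromen-6-yl]methyl}-6-(4-methoxyphenyl)-4H-pyran-4-one | COc1ccc(-c2cc(=O)cc(Cc3c(OC)cc4oc(-c5ccc(OCc6ccccc6)cc5)cc(=O)c4c3OCc3ccccc3)o2)cc1
A4 | alternative 2 | bis(2,4,6-trichlorophenyl) malonate | O=C(CC(=O)Oc1c(Cl)cc(Cl)cc1Cl)Oc1c(Cl)cc(Cl)cc1Cl
A5 | alternative 2 | 5'',4'''-di-O-benzyl ether of the target | COc1ccc(-c2cc(=O)c3c(O)cc(O)c(-c4c(OC)cc5oc(-c6ccc(OCc7ccccc7)cc6)cc(=O)c5c4OCc4ccccc4)c3o2)cc1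
A6 | alternative 3 | 5,7-bis(benzyloxy)-2-(4-methoxyphenyl)-8-(2,4,6-trihydroxyphenyl)-4H-chromen-4-one | COc1ccc(-c2cc(=O)c3c(OCc4ccccc4)cc(OCc4ccccc4)c(-c4c(O)cc(O)cc4O)c3o2)cc1
A7 | alternative 3 | ethyl 4-benzyloxybenzoylacetate | CCOC(=O)CC(=O)c1ccc(OCc2ccccc2)cc1
A8 | alternative 3 | 7''-O-demethyl-5,7,4'''-tri-O-benzyl derivative of the target | COc1ccc(-c2cc(=O)c3c(OCc4ccccc4)cc(OCc4ccccc4)c(-c4c(O)cc5oc(-c6ccc(OCc7ccccc7)cc6)cc(=O)c5c4O)c3o2)cc1
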